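Eremophilane numbering: ring A = C1–C5, C10; ring B = C5–C10, with the ester on C9, OH on C8 and isopropenyl on C7. Ring B is disconnected at C6–C7 and C8–C9. The key step exploits that C9 is an oxygenated carbon which, with ring-fusion C10 and the C6 methylene on quaternary C5 (reached across C8–C7), can be tied into a cyclobutanone (C5–C6–C9–C10) fused to ring A. Strain-driven nickel-catalysed insertion of 2-methylbut-1-en-3-yne into its C9–C6 bond forms both bonds and delivers C7 with its isopropenyl group. The cyclobutanone comes from (S)-carvone by ketene [2+2] cycloaddition; reductive transposition and dihydroxylation then set C7–C9.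

Key step: step 7

Remark: for the bicyclic compounds α/β refer to the face opposite to/of the C5 methyl (C11–C13 = side chain on C7); compounds 14–21 are carried as mixtures of C11 epimers, which converge in step 12.

Step 1
Reactants: 1 (S)-(+)-carvone
Product: 4 (S)-5-acetoxy-2-methylcyclohex-2-en-1-one, via methoxy hydroperoxide 2 (not isolated), via peracetate 3 (not isolated)
Conditions: O3, CH2Cl2/MeOH, −78 °C; then Ac2O, Et3N, DMAP (cat.), −78 °C → rt
Reagents that add atoms: ozone, [O-][O+]=O
Why: Ozonolysis cleaves the electron-rich isopropenyl group in preference to the conjugated enone, methanol traps the carbonyl oxide as the methoxy hydroperoxide, and acetylation triggers a Criegee rearrangement in which the ring carbon migrates to oxygen with retention, so the carvone stereocentre becomes the acetoxy-bearing carbon (future C2).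

Step 2
Reactants: 4 (S)-5-acetoxy-2-methylcyclohex-2-en-1-one
Product: 5 (S)-5-hydroxy-2-methylcyclohex-2-en-1-one
Conditions: K2CO3 (cat.), MeOH, 0 °C
Reagents that add atoms: none
Why: Base-catalysed transesterification with methanol at 0 °C should remove the acetate faster than the β-oxygen is lost by E1cB elimination, and the stereocentre is not involved.

Step 3
Reactants: 5 (S)-5-hydroxy-2-methylcyclohex-2-en-1-one
Product: 6 (S)-5-[(tert-butyldimethylsilyl)oxy]-2-methylcyclohex-2-en-1-one
Conditions: TBSCl, imidazole, DMF, rt
Reagents that add atoms: tert-butyldimethylsilyl chloride, CC(C)(C)[Si](C)(C)Cl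
Why: Standard silylation of a secondary alcohol under weakly basic conditions gives a silyl ether that should survive every step up to the last.

Step 4
Reactants: 6 (S)-5-[(tert-butyldimethylsilyl)oxy]-2-methylcyclohex-2-en-1-one
Product: 8 (3S,5S)-5-[(tert-butyldimethylsilyl)oxy]-2,3-dimethylcyclohex-1-en-1-yl trifluoromethanesulfonate, via lithium enolate 7 (not isolated)
Conditions: CuI, MeLi (2 equiv), Et2O, −78 → −20 °C; then N-(5-chloro-2-pyridyl)triflimide, THF, −78 → 0 °C
Reagents that add atoms: lithium dimethylcuprate, [Li+].C[Cu-]C; N-(5-chloropyridin-2-yl)bis(trifluoromethanesulfonyl)imide, FC(F)(F)S(=O)(=O)N(c1ccc(Cl)cn1)S(=O)(=O)C(F)(F)F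
Why: Cuprate conjugate addition should occur anti to the silyloxy group (axial attack on the half-chair that keeps this group pseudo-equatorial), which sets the future C4 methyl trans to the C2 oxygen, and the regiodefined enolate is trapped on oxygen as the enol triflate.

Step 5
Reactants: 8 (3S,5S)-5-[(tert-butyldimethylsilyl)oxy]-2,3-dimethylcyclohex-1-en-1-yl trifluoromethanesulfonate
Product: 9 tert-butyl{[(1R,5S)-4,5-dimethylcyclohex-3-en-1-yl]oxy}dimethylsilane
Conditions: Pd(OAc)2 (cat.), PPh3, HCO2H, Bu3N, DMF, 60 °C
Reagents that add atoms: none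
Why: Palladium-catalysed formate reduction of the enol triflate (oxidative addition, formate decarboxylation, C–H reductive elimination) replaces OTf by H and leaves the trisubstituted C5=C10 alkene where the enolate was, with no stereocentre touched.

Step 6
Reactants: 9 tert-butyl{[(1R,5S)-4,5-dimethylcyclohex-3-en-1-yl]oxy}dimethylsilane
Product: 11 (1R,2S,4S,6S)-4-[(tert-butyldimethylsilyl)oxy]-1,2-dimethylbicyclo[4.2.0]octan-7-one, via dichlorocyclobutanone 10 (not isolated)
Conditions: Cl3CCOCl, activated Zn dust, POCl3, Et2O, 25–35 °C; then Zn, AcOH, rt on the crude adduct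
Reagents that add atoms: trichloroacetyl chloride, ClC(Cl)(Cl)C(Cl)=O
Why: Ketene [2+2] cycloaddition joins the dichloroketene carbonyl carbon to the less substituted alkene carbon (C10) and the CCl2 carbon to C5 on the face anti to the pseudo-axial allylic C4 methyl, which sets the C5 quaternary centre (methyl cis to the C4 methyl) and a cis ring fusion at C10, and zinc in acetic acid then removes both chlorines by reductive dechlorination.

Step 7
Reactants: 11 (1R,2S,4S,6S)-4-[(tert-butyldimethylsilyl)oxy]-1,2-dimethylbicyclo[4.2.0]octan-7-one; 12 2-methylbut-1-en-3-yne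
Product: 13 cis-fused dienone 2α-(tert-butyldimethylsilyloxy)-10βH-eremophila-7,11-dien-9-one
Conditions: Ni(cod)2 (10 mol %), PCy3 (20 mol %), toluene, 90 °C, 12 (3 equiv) added by syringe pump over 6 h
Reagents that add atoms: none
Why: Zerovalent nickel couples the C9 carbonyl of 11 with the alkyne by oxidative cyclization to an oxanickelacyclopentene (C8–C9 bond), β-carbon elimination then cleaves the strained C9–C6 bond to a seven-membered alkyl(alkenyl)nickel species, and C(sp3)–C(sp2) reductive elimination forms C6–C7, the roughly 25 kcal/mol of cyclobutanone strain paying for the sequence. The closest known reaction type is the nickel-catalysed intermolecular insertion of internal alkynes into cyclobutanones to give cyclohex-2-enones. Ring B is closed by a two-carbon ring expansion, that is by reductive elimination from the seven-membered nickelacycle and not by cyclization of an open chain. No new stereocentre is created: C5 and C10 are not touched, so the cis ring fusion of 11 is carried into 13 and is corrected in step 8. Two selectivities are needed: the alkyne must orient with its CH terminus toward C9, which the small hydrogen substituent and the conjugated alkene (holding its own alkyne carbon on nickel) should both secure, and the C9–C6 rather than the C9–C10 bond must be cleaved, which the preference of β-carbon elimination for the unsubstituted methylene over the ring-fusion methine should secure. The main risk is nickel-mediated oligomerization of the terminal enyne, which slow addition is meant to suppress.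

Step 8
Reactants: 13 cis-fused dienone 2α-(tert-butyldimethylsilyloxy)-10βH-eremophila-7,11-dien-9-one
Product: 15 trans-fused amino enone 12-(dimethylamino)-2α-(tert-butyldimethylsilyloxy)-10αH-eremophil-7-en-9-one, via cis-fused amino enone 14 (not isolated)
Conditions: Me2NH (2 M in MeOH, excess), K2CO3 (0.5 equiv), MeOH, 40 °C
Reagents that add atoms: dimethylamine, CNC
Why: Vinylogous (1,6) aza-Michael addition of dimethylamine to the terminal carbon of the dienone masks the isopropenyl alkene, and carbonate/methoxide enolization toward C10 equilibrates the ring fusion to the trans-decalone, which should be favoured because both ring B carbons syn-axial to the C5 methyl (C7 and C9) are trigonal.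

Step 9
Reactants: 15 trans-fused amino enone 12-(dimethylamino)-2α-(tert-butyldimethylsilyloxy)-10αH-eremophil-7-en-9-one
Product: 16 allylic alcohol 12-(dimethylamino)-2α-(tert-butyldimethylsilyloxy)-10αH-eremophil-7-en-9β-ol
Conditions: i-Bu2AlH (2.5 equiv), CH2Cl2, −78 °C
Reagents that add atoms: none
Why: 1,2-Reduction of the enone by the bulky aluminium hydride should occur from the α face, the β face of C9 being screened by the axial C5 methyl, to give the pseudo-axial 9β-alcohol.

Step 10
Reactants: 16 allylic alcohol 12-(dimethylamino)-2α-(tert-butyldimethylsilyloxy)-10αH-eremophil-7-en-9β-ol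
Product: 19 alkene 12-(dimethylamino)-2α-(tert-butyldimethylsilyloxy)-7αH-10αH-eremophil-8-ene, via sulfonyl hydrazine 17 (not isolated), via allylic diazene 18 (not isolated)
Conditions: o-nitrobenzenesulfonylhydrazide, PPh3, DEAD, THF/N-methylmorpholine, −30 °C → rt
Reagents that add atoms: none
Why: Mitsunobu displacement of the 9β-alcohol by the sulfonyl hydrazide with inversion puts nitrogen on the α face, loss of sulfinic acid gives the allylic diazene, and its retro-ene loss of N2 (reductive allylic transposition) delivers hydrogen suprafacially to the α face of C7, which sets C7 with the side chain β (axial) and moves the alkene to C8=C9.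

Step 11
Reactants: 19 alkene 12-(dimethylamino)-2α-(tert-butyldimethylsilyloxy)-7αH-10αH-eremophil-8-ene
Product: 20 diol 12-(dimethylamino)-2α-(tert-butyldimethylsilyloxy)-7αH-10αH-eremophilane-8α,9α-diol
Conditions: OsO4 (5 mol %), N-methylmorpholine N-oxide, acetone/H2O, rt
Reagents that add atoms: osmium tetroxide, O=[Os](=O)(=O)=O; N-methylmorpholine N-oxide, C[N+]1([O-])CCOCC1; water, O
Why: Catalytic osmium tetroxide syn-dihydroxylation of the only alkene present should occur from the α face, the β face being blocked by the axial C5 methyl and the axial C7 side chain, which sets the 8α and 9α hydroxyl groups in one step.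

Step 12
Reactants: 20 diol 12-(dimethylamino)-2α-(tert-butyldimethylsilyloxy)-7αH-10αH-eremophilane-8α,9α-diol
Product: 22 diol 2α-(tert-butyldimethylsilyloxy)-7αH-10αH-eremophil-11-ene-8α,9α-diol, via amine N-oxide 21 (not isolated)
Conditions: mCPBA (1.05 equiv), CH2Cl2, −20 °C; then DMSO/THF, 50 °C
Reagents that add atoms: none
Why: N-Oxidation of the tertiary amine followed by Cope elimination (syn, five-membered transition state) through the only β-hydrogen, C11–H, regenerates the isopropenyl group, so both C11 epimers converge on one compound.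

Step 13
Reactants: 23 ethyl pent-2-ynoate
Product: 24 ethyl (2Z)-3-methylpent-2-enoate
Conditions: CuI, MeLi (2 equiv), THF, −78 °C; 23, −78 °C; then aq. NH4Cl at −78 °C
Reagents that add atoms: lithium dimethylcuprate, [Li+].C[Cu-]C
Why: syn-Carbocupration of the ynoate at −78 °C and protonation of the vinylcopper with retention place the new methyl cis to H and the ethyl cis to the ester, which is the Z alkene.

Step 14
Reactants: 24 ethyl (2Z)-3-methylpent-2-enoate
Product: 25 (2Z)-3-methylpent-2-enoic acid
Conditions: LiOH, THF/H2O, rt; then dilute HCl to pH 3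
Reagents that add atoms: lithium hydroxide, [Li+].[OH-]
Why: Saponification at room temperature and mild acidification should leave the trisubstituted Z alkene untouched.

Step 15
Reactants: 22 diol 2α-(tert-butyldimethylsilyloxy)-7αH-10αH-eremophil-11-ene-8α,9α-diol; 25 (2Z)-3-methylpent-2-enoic acid
Product: 26 silyl-protected target 2α-(tert-butyldimethylsilyloxy)-8α-hydroxy-7αH-10αH-eremophil-11-en-9α-yl (2Z)-3-methylpent-2-enoate
Conditions: DCC, DMAP (cat.), CH2Cl2, 0 °C → rt
Reagents that add atoms: none
Why: Steglich esterification should acylate the equatorial 9α-hydroxyl in preference to the axial 8α-hydroxyl, which is flanked by the axial C7 substituent and two syn-axial hydrogens, and the mild carbodiimide conditions should keep the Z geometry.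

Step 16
Reactants: 26 silyl-protected target 2α-(tert-butyldimethylsilyloxy)-8α-hydroxy-7αH-10αH-eremophil-11-en-9α-yl (2Z)-3-methylpent-2-enoate
Product: 27 target (1S,2R,3R,4aR,5S,7S,8aR)-2,7-dihydroxy-4a,5-dimethyl-3-(prop-1-en-2-yl)decahydronaphthalen-1-yl (2Z)-3-methylpent-2-enoate
Conditions: HF·pyridine, THF/pyridine, 0 °C → rt
Reagents that add atoms: none
Why: Fluoride-mediated desilylation under mildly acidic conditions should free the C2 hydroxyl without acyl migration between the cis-vicinal C8 and C9 oxygens.

Compound list

1 | (S)-(+)-carvone | CC1=CC[C@@H](CC1=O)C(C)=C | starting material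
2 | (5S)-5-(1-hydroperoxy-1-methoxyethyl)-2-methylcyclohex-2-en-1-one (methoxy hydroperoxide) | CC1=CC[C@@H](CC1=O)C(C)(OC)OO | intermediate
3 | peracetate of 2 | CC1=CC[C@@H](CC1=O)C(C)(OC)OOC(C)=O | intermediate
4 | (S)-5-acetoxy-2-methylcyclohex-2-en-1-one | CC1=CC[C@@H](CC1=O)OC(C)=O | intermediate
5 | (S)-5-hydroxy-2-methylcyclohex-2-en-1-one | CC1=CC[C@@H](CC1=O)O | intermediate
6 | (S)-5-[(tert-butyldimethylsilyl)oxy]-2-methylcyclohex-2-en-1-one | CC1=CC[C@@H](CC1=O)O[Si](C)(C)C(C)(C)C | intermediate
7 | lithium (3S,5S)-5-[(tert-butyldimethylsilyl)oxy]-2,3-dimethylcyclohex-1-en-1-olate | [Li+].CC1=C([O-])C[C@@H](O[Si](C)(C)C(C)(C)C)C[C@@H]1C | intermediate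
8 | (3S,5S)-5-[(tert-butyldimethylsilyl)oxy]-2,3-dimethylcyclohex-1-en-1-yl trifluoromethanesulfonate | CC1=C(OS(=O)(=O)C(F)(F)F)C[C@@H](O[Si](C)(C)C(C)(C)C)C[C@@H]1C | intermediate
9 | tert-butyl{[(1R,5S)-4,5-dimethylcyclohex-3-en-1-yl]oxy}dimethylsilane | CC1=CC[C@@H](O[Si](C)(C)C(C)(C)C)C[C@@H]1C | intermediate
10 | (1R,2S,4S,6S)-4-[(tert-butyldimethylsilyl)oxy]-8,8-dichloro-1,2-dimethylbicyclo[4.2.0]octan-7-one | O=C1C(Cl)(Cl)[C@]2(C)[C@@H](C)C[C@H](O[Si](C)(C)C(C)(C)C)C[C@H]12 | intermediate
11 | (1R,2S,4S,6S)-4-[(tert-butyldimethylsilyl)oxy]-1,2-dimethylbicyclo[4.2.0]octan-7-one | O=C1C[C@]2(C)[C@@H](C)C[C@H](O[Si](C)(C)C(C)(C)C)C[C@H]12 | intermediate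
12 | 2-methylbut-1-en-3-yne | C=C(C)C#C | starting material
13 | cis-fused dienone, 2α-(tert-butyldimethylsilyloxy)-10βH-eremophila-7,11-dien-9-one | C=C(C)C1=CC(=O)[C@H]2C[C@@H](O[Si](C)(C)C(C)(C)C)C[C@H](C)[C@@]2(C)C1 | intermediate
14 | cis-fused amino enone, 12-(dimethylamino)-2α-(tert-butyldimethylsilyloxy)-10βH-eremophil-7-en-9-one (C11 epimers) | CN(C)CC(C)C1=CC(=O)[C@H]2C[C@@H](O[Si](C)(C)C(C)(C)C)C[C@H](C)[C@@]2(C)C1 | intermediate
15 | trans-fused amino enone, 12-(dimethylamino)-2α-(tert-butyldimethylsilyloxy)-10αH-eremophil-7-en-9-one (C11 epimers) | CN(C)CC(C)C1=CC(=O)[C@@H]2C[C@@H](O[Si](C)(C)C(C)(C)C)C[C@H](C)[C@@]2(C)C1 | intermediate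
16 | 12-(dimethylamino)-2α-(tert-butyldimethylsilyloxy)-10αH-eremophil-7-en-9β-ol | CN(C)CC(C)C1=C[C@H](O)[C@@H]2C[C@@H](O[Si](C)(C)C(C)(C)C)C[C@H](C)[C@@]2(C)C1 | intermediate
17 | 9α-[1-(2-nitrobenzenesulfonyl)hydrazinyl] derivative of the 7-ene (sulfonyl hydrazine) | CN(C)CC(C)C1=C[C@@H](N(N)S(=O)(=O)c3ccccc3[N+](=O)[O-])[C@@H]2C[C@@H](O[Si](C)(C)C(C)(C)C)C[C@H](C)[C@@]2(C)C1 | intermediate
18 | 9α-diazenyl derivative of the 7-ene (allylic diazene) | CN(C)CC(C)C1=C[C@@H](N=N)[C@@H]2C[C@@H](O[Si](C)(C)C(C)(C)C)C[C@H](C)[C@@]2(C)C1 | intermediate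
19 | 12-(dimethylamino)-2α-(tert-butyldimethylsilyloxy)-7αH,10αH-eremophil-8-ene | CN(C)CC(C)[C@H]1C[C@]2(C)[C@@H](C)C[C@H](O[Si](C)(C)C(C)(C)C)C[C@H]2C=C1 | intermediate
20 | 12-(dimethylamino)-2α-(tert-butyldimethylsilyloxy)-7αH,10αH-eremophilane-8α,9α-diol | CN(C)CC(C)[C@H]1C[C@]2(C)[C@@H](C)C[C@H](O[Si](C)(C)C(C)(C)C)C[C@H]2[C@H](O)[C@@H]1O | intermediate
21 | N-oxide of 20 | C[N+](C)([O-])CC(C)[C@H]1C[C@]2(C)[C@@H](C)C[C@H](O[Si](C)(C)C(C)(C)C)C[C@H]2[C@H](O)[C@@H]1O | intermediate
22 | 2α-(tert-butyldimethylsilyloxy)-7αH,10αH-eremophil-11-ene-8α,9α-diol | C=C(C)[C@H]1C[C@]2(C)[C@@H](C)C[C@H](O[Si](C)(C)C(C)(C)C)C[C@H]2[C@H](O)[C@@H]1O | intermediate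
23 | ethyl pent-2-ynoate | CCC#CC(=O)OCC | starting material
24 | ethyl (2Z)-3-methylpent-2-enoate | CCOC(=O)/C=C(/C)CC | intermediate
25 | (2Z)-3-methylpent-2-enoic acid | OC(=O)/C=C(/C)CC | intermediate
26 | 2α-(tert-butyldimethylsilyloxy)-8α-hydroxy-7αH,10αH-eremophil-11-en-9α-yl (2Z)-3-methylpent-2-enoate | C=C(C)[C@H]1C[C@]2(C)[C@@H](C)C[C@H](O[Si](C)(C)C(C)(C)C)C[C@H]2[C@H](OC(=O)/C=C(/C)CC)[C@@H]1O | intermediate
27 | (1S,2R,3R,4aR,5S,7S,8aR)-2,7-dihydroxy-4a,5-dimethyl-3-(prop-1-en-2-yl)decahydronaphthalen-1-yl (2Z)-3-methylpent-2-enoate | C=C(C)[C@H]1C[C@]2(C)[C@@H](C)C[C@H](O)C[C@H]2[C@H](OC(=O)/C=C(/C)CC)[C@@H]1O | target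

Total step count: 16. Longest linear sequence: 14 steps (steps 1–12, 15 and 16, from (S)-carvone); steps 13 and 14 make the acid side chain.

Steps most likely to fail

Step 7. Oligomerization or cyclotrimerization of the terminal enyne at zerovalent nickel may outrun oxidative cyclization with the hindered ketone. The fallback replaces the alkyne C–H by C–Si and adds a desilylation. It sets out from 11, which is submitted to the same nickel-catalysed insertion with commercial 2-methyl-4-(trimethylsilyl)but-1-en-3-yne, an internal alkyne of the class for which this insertion is established. This should give the 8-trimethylsilyl dienone F1, the conjugated alkene being expected to keep control of the alkyne orientation. Fluoride-induced protodesilylation of the carbonyl-activated vinylsilane (KF, MeOH, rt; the silyl ether on C2 should be left) then comes back to the route at 13.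

Step 8. The cis/trans equilibration at C10 may stop short, or the preference for the trans-decalone may be small. The fallback uses kinetic instead of thermodynamic control. It sets out from 13, to which dimethylamine is added without carbonate so that the cis-fused amino enone 14 can be isolated. LDA (THF, −78 °C) then removes the C10 α' proton to give the cross-conjugated lithium dienolate F2. Protonation at −78 °C with a hindered phenol should occur at C10 from the α face, the β face being covered by the C5 methyl, and comes back to the route at 15.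

Step 10. Formation of the oxyphosphonium ion at the axial 9β-hydroxyl, which is syn-axial to the C5 methyl, may be slow, so that elimination competes with displacement. The fallback is a palladium-catalysed formate hydrogenolysis. It sets out from 16, which is formylated (formic acetic anhydride, pyridine, 0 °C) to the allylic formate F3. Pd(OAc)2/PBu3 in dioxane (reduced in the flask to zerovalent palladium) ionizes the formate anti to the leaving group, which places palladium on the α face. The palladium formate then loses CO2 and delivers hydride to the more substituted allyl terminus C7 from the same α face, which comes back to the route at 19.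

Further compounds
F1 | step 7 | 2α-(tert-butyldimethylsilyloxy)-8-(trimethylsilyl)-10βH-eremophila-7,11-dien-9-one | C=C(C)C1=C([Si](C)(C)C)C(=O)[C@H]2C[C@@H](O[Si](C)(C)C(C)(C)C)C[C@H](C)[C@@]2(C)C1
F2 | step 8 | lithium 8,10(9)-dienolate of 14 (cross-conjugated dienolate) | [Li+].CN(C)CC(C)C1=CC([O-])=C2C[C@@H](O[Si](C)(C)C(C)(C)C)C[C@H](C)[C@@]2(C)C1
F3 | step 10 | 12-(dimethylamino)-2α-(tert-butyldimethylsilyloxy)-10αH-eremophil-7-en-9β-yl formate | CN(C)CC(C)C1=C[C@H](OC=O)[C@@H]2C[C@@H](O[Si](C)(C)C(C)(C)C)C[C@H](C)[C@@]2(C)C1
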